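**Assumptions (one line each)**
- (R)-4-Methylcyclopent-2-enone (5) is treated as commercially available. Otherwise it comes from (S)-3-methylcyclopentanone by Saegusa oxidation.
- The stereocentre at C8 (the carbon bearing Me and CO2R) is a ~1:1 epimeric mixture in compounds 8–15. It becomes a planar ketene acetal in step 10, so it does not matter.
- Atom labels: C1 bears Et and C2 is the ring =CH. C3 is CHMe, and C4 and C9 are the ring-fusion carbons. C5(Me)=C6H is the ring alkene, C7 carries Me and the dienyl chain, and C8 carries Me and CO2H.

**Retrosynthetic overview**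
1. Not the biomimetic intramolecular Diels–Alder (IMDA). The cyclohexene is closed last by RCM (C5=C6) of a 1,1-disubstituted isopropenyl alkene (on C4) and a quaternary-carbon vinyl group (on C7).
2. The vicinal quaternary centres C7/C8 and the CO2H come from one Ireland–Claisen rearrangement of an all-E trienyl ester. The side chain is carried in on the allylic alcohol.
3. The cyclopentene (Et at C1) comes from a kinetic enol triflate and Negishi ethylation of a cyclopentanone.
4. That cyclopentanone, with C3/C4/C9 all-trans, comes from tandem conjugate addition–aldol on (R)-4-methylcyclopentenone, then dehydration and conjugate reduction.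
5. Ring order: cyclopentanone → cyclopentene → cyclohexene.

---

**Step 1**
Reactants: 1 (E)-4-phenylbut-3-en-2-one; 2 ethyl (E)-4-(diethoxyphosphoryl)-3-methylbut-2-enoate
Product: 3 ethyl (2E,4E,6E)-3,5-dimethyl-7-phenylhepta-2,4,6-trienoate
Conditions: NaH, THF, 0 °C → 25 °C; separate the all-E isomer by chromatography
Reagents that add atoms: none
Why: Horner–Wadsworth–Emmons olefination of the ketone keeps the 2E alkene of 2 and gives the new C4=C5 alkene mainly E (retinoid-type chain extension); there are no stereocentres.

**Step 2**
Reactants: 3
Product: 4 (2E,4E,6E)-3,5-dimethyl-7-phenylhepta-2,4,6-trien-1-ol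
Conditions: DIBAL-H (2.5 equiv), CH2Cl2, −78 °C
Reagents that add atoms: none
Why: DIBAL reduces the ester 1,2 to the allylic alcohol and leaves the triene untouched, which gives the E-configured allylic alcohol needed for the Claisen step.

**Step 3**
Reactants: 5 (R)-4-methylcyclopent-2-en-1-one; 6 isopropenylmagnesium bromide; 7 methyl pyruvate
Product: 8 aldol adduct (4-Me and 5-isopropenyl trans on the cyclopentanone)
Conditions: 6 (1.3 equiv), CuBr·SMe2 (10 mol%), THF, −78 °C; then 7 (1.5 equiv), −78 → −30 °C
Reagents that add atoms: none (all atoms come from the numbered reactants)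
Why: Cu-catalysed 1,4-addition occurs anti to the C3 methyl, which sets C4 trans to C3-Me; the regiospecific C9 magnesium enolate is then trapped by the pyruvate ketone in an aldol (three-component coupling). The C8/C9 stereochemistry formed here is erased in step 4.

**Step 4**
Reactants: 8
Product: 9 methyl 2-[4-methyl-2-oxo-5-(prop-1-en-2-yl)cyclopentylidene]propanoate (E/Z mixture)
Conditions: Burgess reagent, PhMe, 60 °C
Reagents that add atoms: none
Why: Syn-dehydration toward the acidic α-C9–H gives the conjugated alkylidene (E1cB-like); C4 is untouched and the E/Z ratio is irrelevant.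

**Step 5**
Reactants: 9
Product: 10 methyl 2-[4-methyl-2-oxo-5-(prop-1-en-2-yl)cyclopentyl]propanoate (all-trans ring; C8 epimers)
Conditions: Stryker's reagent (5 mol%), PhSiH3, PhMe, 0 °C; then DBU, CH2Cl2, 25 °C
Reagents that add atoms: none
Why: Cu–H 1,4-reduction leaves the isopropenyl group intact, and DBU epimerises the α-keto centre C9 to the thermodynamic trans isomer, which sets C9 trans to the C4 substituent.

**Step 6**
Reactants: 10
Product: 11 cyclopentenyl triflate (C1-OTf, C1=C2)
Conditions: KHMDS (1.05 equiv), THF, −78 °C; then PhNTf2
Reagents that add atoms: PhNTf2, O=S(=O)(N(c1ccccc1)S(=O)(=O)C(F)(F)F)C(F)(F)F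
Why: Kinetic deprotonation at the unhindered CH2 (C2) rather than the tertiary C9–H gives the regiodefined enol triflate (enolate trapping), so C9 is not epimerised.

**Step 7**
Reactants: 11; 12 diethylzinc
Product: 13 methyl 2-[2-ethyl-4-methyl-5-(prop-1-en-2-yl)cyclopent-2-en-1-yl]propanoate
Conditions: Pd(PPh3)4 (5 mol%), LiCl, THF, 60 °C
Reagents that add atoms: none (the Et group comes from numbered 12)
Why: Negishi-type coupling of the vinyl triflate with Et2Zn installs the C1 ethyl group and fixes the C1=C2 alkene; esters and alkenes survive.

**Step 8**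
Reactants: 13
Product: 14 the corresponding carboxylic acid
Conditions: LiOH·H2O, THF/MeOH/H2O, 50 °C; then H3O+
Reagents that add atoms: water/hydroxide (the O atom of the acid OH)
Why: Saponification of the unhindered secondary ester; C8 epimerisation is irrelevant.

**Step 9**
Reactants: 14; 4
Product: 15 (2E,4E,6E)-3,5-dimethyl-7-phenylhepta-2,4,6-trien-1-yl ester of 14
Conditions: 2,4,6-Cl3C6H2COCl, Et3N, THF, 0 °C; then 4, DMAP, PhMe, 25 °C
Reagents that add atoms: none
Why: Yamaguchi esterification under basic conditions avoids ionisation of the acid-sensitive trienyl alcohol.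

**Step 10**
Reactants: 15
Product: 16 (4E,6E)-2-[2-ethyl-4-methyl-5-(prop-1-en-2-yl)cyclopent-2-en-1-yl]-3-ethenyl-2,3,5-trimethyl-7-phenylhepta-4,6-dienoic acid
Conditions: LDA (1.5 equiv), THF/HMPA 4:1, −78 °C; TBSCl; warm to 60 °C (sealed tube); then 1 M HCl/THF
Reagents that add atoms: none (the transient TBS ester is cleaved on acidic work-up)
Why: Proposed new method: HMPA enolisation puts the large C9 group cis to OSi and Me cis to the allyl oxygen. With the E-trienyl allyl unit, a chair [3,3] TS then has C9 and the dienyl group equatorial and both methyls axial, delivering the required C7/C8 relative configuration, while approach anti to the C4 isopropenyl is expected to control C8 versus C9. The closest known reaction is the Ireland–Claisen rearrangement forming vicinal quaternary centres, and the acid is released directly.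

**Step 11**
Reactants: 16
Product: 17 methyl ester of 16
Conditions: TMSCHN2, MeOH/PhMe, 0 → 25 °C
Reagents that add atoms: TMSCHN2, C[Si](C)(C)C=[N+]=[N-]
Why: Diazoalkane O-methylation works even on this hindered acid because it does not depend on attack at the carbonyl; the ester is needed because the free acid would interfere with the Ru catalyst in step 12.

**Step 12**
Reactants: 17
Product: 18 methyl ester of the target
Conditions: Hoveyda–Grubbs II (10 mol%), PhMe (2 mM), 100 °C, Ar sweep to remove ethylene
Reagents that add atoms: none
Why: Proposed new method: the Ru carbene initiates on the unhindered vinyl group and closes onto the isopropenyl alkene, forming the trisubstituted C5=C6 ring alkene, with ethylene loss driving the reaction. The closest known reaction is RCM of a 1,1-disubstituted plus monosubstituted alkene to a trisubstituted cyclohexene, and the trans ring fusion is enforced by the all-trans cyclopentene. C3, C4, C7, C8 and C9 are untouched, and the hindered trisubstituted styryl-diene is expected to be slow to react with Ru.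

**Step 13**
Reactants: 18
Product: 19 Zyggomphic acid B
Conditions: LiSPr (from PrSH and n-BuLi), HMPA, THF, 25 °C; then H3O+
Reagents that add atoms: none (the methyl leaves as MeSPr)
Why: Thiolate SN2 demethylation cleaves the methyl ester regardless of steric hindrance at the carbonyl; C8 is quaternary, so there is no epimerisation risk.

---

**Compound list**

1 | (E)-4-phenylbut-3-en-2-one | CC(=O)/C=C/c1ccccc1 | starting material
2 | ethyl (E)-4-(diethoxyphosphoryl)-3-methylbut-2-enoate | CCOC(=O)/C=C(\C)CP(=O)(OCC)OCC | starting material
3 | ethyl (2E,4E,6E)-3,5-dimethyl-7-phenylhepta-2,4,6-trienoate | CCOC(=O)/C=C(\C)/C=C(\C)/C=C/c1ccccc1 | intermediate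
4 | (2E,4E,6E)-3,5-dimethyl-7-phenylhepta-2,4,6-trien-1-ol | OC/C=C(\C)/C=C(\C)/C=C/c1ccccc1 | intermediate
5 | (R)-4-methylcyclopent-2-en-1-one | C[C@@H]1CC(=O)C=C1 | starting material
6 | isopropenylmagnesium bromide | C=C(C)[Mg]Br | starting material
7 | methyl pyruvate | CC(=O)C(=O)OC | starting material
8 | methyl 2-hydroxy-2-methyl-2-[4-methyl-2-oxo-5-(prop-1-en-2-yl)cyclopentyl]propanoate (4,5-trans) | O=C1C[C@@H](C)[C@H](C(C)=C)C1C(C)(O)C(=O)OC | intermediate
9 | methyl 2-[4-methyl-2-oxo-5-(prop-1-en-2-yl)cyclopentylidene]propanoate | O=C1C[C@@H](C)[C@H](C(C)=C)C1=C(C)C(=O)OC | intermediate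
10 | methyl 2-[4-methyl-2-oxo-5-(prop-1-en-2-yl)cyclopentyl]propanoate (all-trans ring) | O=C1C[C@@H](C)[C@H](C(C)=C)[C@H]1C(C)C(=O)OC | intermediate
11 | cyclopentenyl triflate of 10 | O=S(=O)(OC1=C[C@@H](C)[C@H](C(C)=C)[C@H]1C(C)C(=O)OC)C(F)(F)F | intermediate
12 | diethylzinc | CC[Zn]CC | starting material
13 | methyl 2-[2-ethyl-4-methyl-5-(prop-1-en-2-yl)cyclopent-2-en-1-yl]propanoate | CCC1=C[C@@H](C)[C@H](C(C)=C)[C@H]1C(C)C(=O)OC | intermediate
14 | corresponding carboxylic acid | CCC1=C[C@@H](C)[C@H](C(C)=C)[C@H]1C(C)C(=O)O | intermediate
15 | trienyl ester of 14 | CCC1=C[C@@H](C)[C@H](C(C)=C)[C@H]1C(C)C(=O)OC/C=C(\C)/C=C(\C)/C=C/c1ccccc1 | intermediate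
16 | Claisen acid (3-ethenyl-2,3,5-trimethyl-7-phenylhepta-4,6-dienoic acid bearing the cyclopentenyl group) | CCC1=C[C@@H](C)[C@H](C(C)=C)[C@H]1[C@@](C)(C(=O)O)[C@](C)(C=C)/C=C(C)/C=C/c1ccccc1 | intermediate
17 | methyl ester of 16 | CCC1=C[C@@H](C)[C@H](C(C)=C)[C@H]1[C@@](C)(C(=O)OC)[C@](C)(C=C)/C=C(C)/C=C/c1ccccc1 | intermediate
18 | methyl ester of Zyggomphic acid B | CCC1=C[C@@H](C)[C@@H]2C(C)=C[C@](C)(/C=C(C)/C=C/c3ccccc3)[C@](C)(C(=O)OC)[C@@H]12 | intermediate
19 | Zyggomphic acid B | CCC1=C[C@@H](C)[C@@H]2C(C)=C[C@](C)(/C=C(C)/C=C/c3ccccc3)[C@](C)(C(=O)O)[C@@H]12 | target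

---

**Totals**
- Total steps: 13.
- Longest linear sequence: 11 steps (5 → 19, steps 3–13). The trienol arm is 2 steps and joins at step 9.

**Three steps most likely to fail**
1. **Step 10 (Ireland–Claisen).** Forming two adjacent quaternary carbons may need forcing conditions, and facial control relative to C9 is uncertain.
   Fallback (different approach): drop the [3,3] and form C7–C8 by a 6-endo intramolecular Michael addition of a β-keto ester donor (at C7) onto an alkylidene cyclopentanone acceptor like 9. Then install C5=C6 through the C6 ketone by enol triflate formation and Pd/HCO2H reduction, and build the side chain from a C7 ester by olefination.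
2. **Step 12 (RCM).** The hindered isopropenyl/vinyl closure, next to quaternary centres and with a competing styryl-diene, may stall or oligomerise.
   Fallback (different approach): use a C5 methyl ketone and a C6 aldehyde instead, and close the ring by intramolecular McMurry coupling (TiCl3/Zn–Cu). This needs a vinylcuprate plus Wacker oxidation in step 3 and a masked-aldehyde allylic alcohol in step 9.
3. **Steps 4–5 (tetrasubstituted alkylidene, then reduction and C9 equilibration).** Dehydration may give the wrong alkene isomer, and the reduction or epimerisation may be poor.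
   Fallback (different approach): skip the aldol/dehydration/reduction and trap the step-3 enolate directly with methyl 2-iodopropionate in THF/HMPA to give 10 in one step. Alternatively, build C9–C8 by an Ireland–Claisen on a cyclopentenyl ester.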